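The time of reading comes first: the questions concern the moment when 5.0% of the starting material has left, so that moment needs a clock.

| flask | starting material | partner | free catalyst | remark |
|---|---|---|---|---|
| alpha | 0.50 M | 0.54 equiv | 2 mol% | run made earlier |
| zeta | 0.50 M | 1.2 equiv | 2 mol% | run made earlier |
| eta | 0.25 M | 0.80 equiv | 2 mol% | run made earlier |
| flask | 0.50 M | 0.800 equiv | 2 mol% |  |

- alpha (time / min: product / %): 2.50: 3.5; 4.00: 6.3; 8.00: 15.4; 12.0: 22.7; 20.0: 32.2; 30.0: 36.2
- zeta (time / min: product / %): 2.00: 2.3; 6.00: 14.6; 12.0: 32.0; 20.0: 48.3; 25.0: 53.3; 30.0: 58.3
- eta (time / min: product / %): 2.50: 0.9; 5.00: 3.4; 10.0: 8.9; 15.0: 14.7; 30.0: 28.9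

(scatter of a reading: 0.3 percentage points)

- apparent order in free catalyst when 5.0% of the starting material are converted (percent change of the rate of making product for one percent more free catalyst charged)
- apparent order in partner when 5.0% of the starting material are converted (percent change of the rate of making product for one percent more partner charged)

- candidate steps: starting material + free catalyst -> free catalyst + open intermediate; free catalyst + open intermediate <-> catalyst intermediate; partner + catalyst intermediate <-> free catalyst + product
- what has left starting material counts as converted, also if it is not yet product

Free catalyst opens starting material without partner, a pseudo-first-order loss with time constant τ. Product follows from open intermediate, so early on product ≈ r·t·t/(2τ), with r the later steady rate. Alpha gives r ≈ 0.0227 min⁻¹ as a fraction of the charge, and its first reading then gives τ ≈ 2.03 min.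

But this curvature might have another origin. Eta has half of alpha's c(free catalyst), and the same reading there gives 3.82 min, twice alpha's, as a clock run by free catalyst should.

The flask has alpha's c(free catalyst), so the mark time, τ·ln(1/(1 − conversion)), the time to reach the mark, is 0.104 min. The reading of r is rough, yet doubling this gives 0.208 min, still within the first minute.

At the mark, conversion sets c(open intermediate), while more catalyst shortens the mark time. If catalyst intermediate outlives the mark time, it piles up with c(free catalyst) times elapsed time, which the charge leaves unchanged, so the orders are 0 in catalyst and 1 in partner. If it is short-lived, the rate equals its making, and the orders swap. Between these, they add to about 1. My reckoning gives no figure for that lifetime, so it commits to a sum near 1 and to neither order alone.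

The forecast gives 0.85 and 0.4, on the ground that “In the flask, 5% conversion comes at about 1.3 min, still inside the lag.” Its mark time and mine differ.

The flask gives 0.54 in free catalyst and 0.54 in partner.

    starting material + free catalyst → free catalyst + open intermediate (k = 32.0 M⁻¹ min⁻¹)
    free catalyst + open intermediate ⇌ catalyst intermediate (K = 3.30 M⁻¹, k = 6.70 M⁻¹ min⁻¹)
    partner + catalyst intermediate ⇌ free catalyst + product (K = 2.40, k = 32.0 M⁻¹ min⁻¹)

The flask reaches the mark at 0.161 min, later than my estimate of 0.104 min, and by the forward step at the charged partner catalyst intermediate has a half-life of 0.0542 min, about a third of that time. At 0.161 min it holds 0.700% of the catalyst, about half of the share at which its making and use balance, counting forward steps, 1.31%.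

All runs are calculated with made-up constants, and the scatter is random.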